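**Retrosynthetic overview**
1. The target comes from its tris-TBS ether by fluoride. The saturated C1'–C11' tether comes from a C1'=C2'–C3'(=O) enone by erasing the C3' oxygen (1,4-reduction, C=O reduction, mesylate, hydride).
2. The key bond is C1'–C2'. It is made by an intermolecular crossed aldol addition (then dehydration) of the kinetic lithium enolate of (11E)-hexadec-11-en-2-one to a non-enolisable ring aldehyde.
3. The ring aldehyde comes from (−)-quinic acid. C1, C4 and C5 are kept unchanged, CO2H becomes C1', and C3–OH leaves as the C2=C3 alkene (triflate, PhSe− inversion, selenoxide syn-elimination).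
4. The methyl ketone comes from dec-9-en-1-ol and hex-1-yne (alkynylation, Na/NH3 for the E-alkene, Wacker oxidation of the terminal alkene).
5. Rings: the carbocycle is never built, because it is the ring of quinic acid. Only a temporary 1,4-dioxane acetal ring is closed in step 5 and opened in step 9.

Assumption: ring atoms keep the quinic acid numbering C1–C6 (C1 carries the side chain), side-chain atoms are C1'–C17', and TBS means tert-butyldimethylsilyl.

**Route**

Step 1
Reactants: 1 dec-9-en-1-ol
Product: 2 10-bromodec-1-ene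
Conditions: CBr4, PPh3, CH2Cl2, 0 °C to rt
Reagents that add atoms: carbon tetrabromide, BrC(Br)(Br)Br
Why: In this Appel reaction the primary alkoxyphosphonium ion is displaced by bromide (SN2) under neutral conditions that leave the terminal alkene alone.

Step 2
Reactants: 2 10-bromodec-1-ene; 3 hex-1-yne
Product: 5 hexadec-1-en-11-yne, via hex-1-ynyllithium 4 (not isolated)
Conditions: 3, n-BuLi, THF, −78 to 0 °C; then 2, DMPU, 0 °C to rt
Reagents that add atoms: none
Why: Acetylide alkylation (SN2) of an unhindered primary bromide in a dipolar cosolvent is a standard way to make dialkylalkynes.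

Step 3
Reactants: 5 hexadec-1-en-11-yne
Product: 6 (11E)-hexadeca-1,11-diene
Conditions: Na, NH3(l)/THF, −33 °C; then solid NH4Cl
Reagents that add atoms: none
Why: Dissolving-metal reduction goes through the more stable trans vinyl radical and anion, which sets the E-alkene (>98 %), and the isolated terminal alkene is inert because no alcohol is present.

Step 4
Reactants: 6 (11E)-hexadeca-1,11-diene
Product: 7 (11E)-hexadec-11-en-2-one
Conditions: PdCl2 (10 mol %), CuCl (1 equiv), O2 (1 atm), DMF/H2O 7:1, rt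
Reagents that add atoms: water, O
Why: In this Tsuji–Wacker oxidation the terminal alkene binds palladium far faster than the internal E-alkene and takes up water in the Markovnikov sense, giving the methyl ketone while CuCl/O2 reoxidise the palladium.

Step 5
Reactants: 8 (−)-quinic acid
Product: 9 methyl (1S,3R,4R,5R)-1,3-dihydroxy-4,5-[(2S,3S)-2,3-dimethoxybutane-2,3-diylbis(oxy)]cyclohexane-1-carboxylate
Conditions: butane-2,3-dione, HC(OMe)3, MeOH, CSA (cat.), reflux
Reagents that add atoms: butane-2,3-dione, CC(=O)C(C)=O; methanol, CO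
Why: Butane-2,3-diacetal formation with concurrent Fischer esterification selects the only trans-diequatorial vicinal diol (C4/C5), and the anomeric effect places both OMe groups axial, which fixes the two acetal centres as S,S.

Step 6
Reactants: 9 diacetal-protected methyl quinate
Product: 10 methyl (1R,3R,4S,5R)-1-hydroxy-3-(trifluoromethylsulfonyloxy)-4,5-[(2S,3S)-2,3-dimethoxybutane-2,3-diylbis(oxy)]cyclohexane-1-carboxylate
Conditions: Tf2O, pyridine, CH2Cl2, −20 to 0 °C (cold aqueous work-up, used crude)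
Reagents that add atoms: triflic anhydride, O=S(=O)(OS(=O)(=O)C(F)(F)F)C(F)(F)F
Why: O-Sulfonylation takes the secondary C3–OH and not the hindered, electron-poor tertiary α-hydroxy ester OH, and no C–O bond breaks, so C3 keeps its configuration.

Step 7
Reactants: 10 C3 triflate
Product: 11 methyl (1R,3S,4S,5R)-1-hydroxy-3-(phenylselanyl)-4,5-[(2S,3S)-2,3-dimethoxybutane-2,3-diylbis(oxy)]cyclohexane-1-carboxylate
Conditions: PhSeSePh, NaBH4 (added only until colourless), EtOH, 0 °C; then 10 in THF, 0 °C to rt
Reagents that add atoms: diphenyl diselenide, c1ccc(cc1)[Se][Se]c1ccccc1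
Why: SN2 displacement of the axial triflate by the soft, weakly basic selenolate proceeds with clean inversion and gives the equatorial C3 selenide.

Step 8
Reactants: 11 C3 phenyl selenide
Product: 13 methyl (1R,4R,5R)-1-hydroxy-4,5-[(2S,3S)-2,3-dimethoxybutane-2,3-diylbis(oxy)]cyclohex-2-ene-1-carboxylate, via selenoxide 12 (not isolated)
Conditions: 30 % H2O2, THF, 0 °C to rt
Reagents that add atoms: none
Why: Selenoxide syn-elimination runs away from an oxygen-bearing carbon, so the C2–H is taken rather than the C4–H and only the C2=C3 alkene forms, with C1, C4 and C5 untouched.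

Step 9
Reactants: 13 diacetal-protected cyclohexene ester
Product: 14 methyl (1R,4R,5R)-1,4,5-trihydroxycyclohex-2-ene-1-carboxylate
Conditions: TFA/H2O 9:1, rt; evaporate with toluene
Reagents that add atoms: none
Why: This is acid hydrolysis of the bis-acetal, done at this stage because the ester on C1 destabilises an allyl cation and so protects the tertiary allylic alcohol from ionisation, and only acetal C–O bonds break.

Step 10
Reactants: 14 triol ester
Product: 15 methyl (1R,4R,5R)-1,4,5-tris(tert-butyldimethylsilyloxy)cyclohex-2-ene-1-carboxylate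
Conditions: TBSOTf, 2,6-lutidine, CH2Cl2, 0 °C to rt
Reagents that add atoms: tert-butyldimethylsilyl triflate, CC(C)(C)[Si](C)(C)OS(=O)(=O)C(F)(F)F
Why: Silyl ether formation with the triflate is strong enough to cap the tertiary OH as well, which gives groups that come off later without acid.

Step 11
Reactants: 15 tris-TBS ester
Product: 16 [(1R,4R,5R)-1,4,5-tris(tert-butyldimethylsilyloxy)cyclohex-2-en-1-yl]methanol
Conditions: iBu2AlH, CH2Cl2, −78 to 0 °C; aq. KNaC4H4O6
Reagents that add atoms: none
Why: Full hydride reduction of the ester to the primary alcohol avoids the uncertain partial reduction of a hindered ester and leaves silyl ethers and the alkene intact.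

Step 12
Reactants: 16 neopentyl-type primary alcohol
Product: 17 (1R,4R,5R)-1,4,5-tris(tert-butyldimethylsilyloxy)cyclohex-2-ene-1-carbaldehyde
Conditions: Dess–Martin periodinane, CH2Cl2, rt
Reagents that add atoms: none
Why: Dess–Martin oxidation is mild and neutral, and the aldehyde has no α-hydrogen, so it can neither epimerise nor move into conjugation.

Step 13
Reactants: 7 (11E)-hexadec-11-en-2-one; 17 ring aldehyde
Product: 19 (12E)-1-hydroxy-1-[(1R,4R,5R)-1,4,5-tris(tert-butyldimethylsilyloxy)cyclohex-2-en-1-yl]heptadec-12-en-3-one (both C1' epimers), via lithium enolate 18 (not isolated)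
Conditions: 7, LiN(iPr)2, THF, −78 °C; then 17, −78 °C; aq. NH4Cl at −78 °C
Reagents that add atoms: none
Why: In this directed crossed aldol addition, kinetic deprotonation gives the methyl-side enolate and the aldehyde cannot enolise, so only the C1'–C2' bond forms, and the new C1' carbinol centre is unselective but is erased in step 14.

Step 14
Reactants: 19 aldol adduct
Product: 21 (1E,12E)-1-[(1R,4R,5R)-1,4,5-tris(tert-butyldimethylsilyloxy)cyclohex-2-en-1-yl]heptadeca-1,12-dien-3-one, via C1' mesylate 20 (not isolated)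
Conditions: MsCl, Et3N, CH2Cl2, 0 °C; then DBU, rt
Reagents that add atoms: none
Why: Mesylation followed by E1cB elimination of the β-mesyloxy ketone completes the aldol condensation and gives the E-enone, and C1 carries no hydrogen that base could remove.

Step 15
Reactants: 21 enone
Product: 23 (12E)-1-[(1R,4R,5R)-1,4,5-tris(tert-butyldimethylsilyloxy)cyclohex-2-en-1-yl]heptadec-12-en-3-one, via copper enolate 22 (not isolated)
Conditions: [(Ph3P)CuH]6, toluene, H2O (5 equiv), rt
Reagents that add atoms: none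
Why: Copper hydride conjugate reduction delivers hydride only to the β-carbon of the enone, water protonates the enolate, and the two isolated alkenes are not touched.

Step 16
Reactants: 23 saturated ketone
Product: 24 (12E)-1-[(1R,4R,5R)-1,4,5-tris(tert-butyldimethylsilyloxy)cyclohex-2-en-1-yl]heptadec-12-en-3-ol (both C3' epimers)
Conditions: NaBH4, MeOH/THF, 0 °C
Reagents that add atoms: none
Why: Borohydride reduction of an unhindered dialkyl ketone is routine, and the C3' centre forms unselectively and is erased in step 18.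

Step 17
Reactants: 24 secondary alcohol
Product: 25 C3' methanesulfonate of 24
Conditions: MsCl, Et3N, CH2Cl2, 0 °C
Reagents that add atoms: methanesulfonyl chloride, CS(=O)(=O)Cl
Why: Mesylation through the sulfene is fast on an unhindered secondary alcohol.

Step 18
Reactants: 25 secondary mesylate
Product: 26 (1R,4R,5R)-1,4,5-tris(tert-butyldimethylsilyloxy)-1-[(12E)-heptadec-12-en-1-yl]cyclohex-2-ene
Conditions: LiEt3BH, THF, 0 °C to rt
Reagents that add atoms: none
Why: SN2 hydride displacement of an open-chain secondary sulfonate is an ionic deoxygenation, so no C3' radical arises that could close in a 5-exo fashion onto the ring alkene.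

Step 19
Reactants: 26 tris-TBS ether
Product: 27 (1R,4R,5R)-1-[(12E)-heptadec-12-en-1-yl]cyclohex-2-ene-1,4,5-triol
Conditions: Bu4NF, THF, rt to 45 °C
Reagents that add atoms: none
Why: Fluoride-driven desilylation breaks only Si–O bonds under non-acidic conditions, so the acid-sensitive tertiary allylic alcohol and all three stereocentres survive.

**Compound list**
1 | dec-9-en-1-ol | OCCCCCCCCC=C | starting material
2 | 10-bromodec-1-ene | BrCCCCCCCCC=C | intermediate
3 | hex-1-yne | CCCCC#C | starting material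
4 | hex-1-ynyllithium | CCCCC#C[Li] | intermediate
5 | hexadec-1-en-11-yne | CCCCC#CCCCCCCCCC=C | intermediate
6 | (11E)-hexadeca-1,11-diene | CCCC/C=C/CCCCCCCCC=C | intermediate
7 | (11E)-hexadec-11-en-2-one | CCCC/C=C/CCCCCCCCC(C)=O | intermediate
8 | (−)-quinic acid, (1S,3R,4S,5R)-1,3,4,5-tetrahydroxycyclohexane-1-carboxylic acid | OC(=O)[C@]1(O)C[C@@H](O)[C@@H](O)[C@H](O)C1 | starting material
9 | methyl (1S,3R,4R,5R)-1,3-dihydroxy-4,5-[(2S,3S)-2,3-dimethoxybutane-2,3-diylbis(oxy)]cyclohexane-1-carboxylate | COC(=O)[C@]1(O)C[C@@H](O)[C@H]2O[C@](C)(OC)[C@@](C)(OC)O[C@@H]2C1 | intermediate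
10 | C3 triflate of 9 (1R,3R,4S,5R) | COC(=O)[C@]1(O)C[C@@H](OS(=O)(=O)C(F)(F)F)[C@H]2O[C@](C)(OC)[C@@](C)(OC)O[C@@H]2C1 | intermediate
11 | C3-inverted phenyl selenide (1R,3S,4S,5R) | COC(=O)[C@]1(O)C[C@H]([Se]c3ccccc3)[C@H]2O[C@](C)(OC)[C@@](C)(OC)O[C@@H]2C1 | intermediate
12 | selenoxide of 11 (mixture at Se) | COC(=O)[C@]1(O)C[C@H]([Se](=O)c3ccccc3)[C@H]2O[C@](C)(OC)[C@@](C)(OC)O[C@@H]2C1 | intermediate
13 | methyl (1R,4R,5R)-1-hydroxy-4,5-[(2S,3S)-2,3-dimethoxybutane-2,3-diylbis(oxy)]cyclohex-2-ene-1-carboxylate | COC(=O)[C@]1(O)C=C[C@H]2O[C@](C)(OC)[C@@](C)(OC)O[C@@H]2C1 | intermediate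
14 | methyl (1R,4R,5R)-1,4,5-trihydroxycyclohex-2-ene-1-carboxylate | COC(=O)[C@]1(O)C=C[C@@H](O)[C@H](O)C1 | intermediate
15 | methyl (1R,4R,5R)-1,4,5-tris(tert-butyldimethylsilyloxy)cyclohex-2-ene-1-carboxylate | COC(=O)[C@]1(O[Si](C)(C)C(C)(C)C)C=C[C@@H](O[Si](C)(C)C(C)(C)C)[C@H](O[Si](C)(C)C(C)(C)C)C1 | intermediate
16 | [(1R,4R,5R)-1,4,5-tris(tert-butyldimethylsilyloxy)cyclohex-2-en-1-yl]methanol | OC[C@]1(O[Si](C)(C)C(C)(C)C)C=C[C@@H](O[Si](C)(C)C(C)(C)C)[C@H](O[Si](C)(C)C(C)(C)C)C1 | intermediate
17 | (1R,4R,5R)-1,4,5-tris(tert-butyldimethylsilyloxy)cyclohex-2-ene-1-carbaldehyde | O=C[C@]1(O[Si](C)(C)C(C)(C)C)C=C[C@@H](O[Si](C)(C)C(C)(C)C)[C@H](O[Si](C)(C)C(C)(C)C)C1 | intermediate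
18 | lithium (11E)-hexadeca-1,11-dien-2-olate | CCCC/C=C/CCCCCCCCC(=C)O[Li] | intermediate
19 | aldol adduct, (12E)-1-hydroxy-1-[ring]heptadec-12-en-3-one, both C1' epimers | CCCC/C=C/CCCCCCCCC(=O)CC(O)[C@]1(O[Si](C)(C)C(C)(C)C)C=C[C@@H](O[Si](C)(C)C(C)(C)C)[C@H](O[Si](C)(C)C(C)(C)C)C1 | intermediate
20 | C1' methanesulfonate of 19 | CCCC/C=C/CCCCCCCCC(=O)CC(OS(C)(=O)=O)[C@]1(O[Si](C)(C)C(C)(C)C)C=C[C@@H](O[Si](C)(C)C(C)(C)C)[C@H](O[Si](C)(C)C(C)(C)C)C1 | intermediate
21 | (1E,12E)-1-[ring]heptadeca-1,12-dien-3-one | CCCC/C=C/CCCCCCCCC(=O)/C=C/[C@]1(O[Si](C)(C)C(C)(C)C)C=C[C@@H](O[Si](C)(C)C(C)(C)C)[C@H](O[Si](C)(C)C(C)(C)C)C1 | intermediate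
22 | copper enolate of 23 (phosphine ligand omitted) | CCCC/C=C/CCCCCCCCC(O[Cu])=CC[C@]1(O[Si](C)(C)C(C)(C)C)C=C[C@@H](O[Si](C)(C)C(C)(C)C)[C@H](O[Si](C)(C)C(C)(C)C)C1 | intermediate
23 | (12E)-1-[ring]heptadec-12-en-3-one | CCCC/C=C/CCCCCCCCC(=O)CC[C@]1(O[Si](C)(C)C(C)(C)C)C=C[C@@H](O[Si](C)(C)C(C)(C)C)[C@H](O[Si](C)(C)C(C)(C)C)C1 | intermediate
24 | (12E)-1-[ring]heptadec-12-en-3-ol, both C3' epimers | CCCC/C=C/CCCCCCCCC(O)CC[C@]1(O[Si](C)(C)C(C)(C)C)C=C[C@@H](O[Si](C)(C)C(C)(C)C)[C@H](O[Si](C)(C)C(C)(C)C)C1 | intermediate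
25 | C3' methanesulfonate of 24 | CCCC/C=C/CCCCCCCCC(OS(C)(=O)=O)CC[C@]1(O[Si](C)(C)C(C)(C)C)C=C[C@@H](O[Si](C)(C)C(C)(C)C)[C@H](O[Si](C)(C)C(C)(C)C)C1 | intermediate
26 | (1R,4R,5R)-1,4,5-tris(tert-butyldimethylsilyloxy)-1-[(12E)-heptadec-12-en-1-yl]cyclohex-2-ene | CCCC/C=C/CCCCCCCCCCC[C@]1(O[Si](C)(C)C(C)(C)C)C=C[C@@H](O[Si](C)(C)C(C)(C)C)[C@H](O[Si](C)(C)C(C)(C)C)C1 | intermediate
27 | (1R,4R,5R)-1-[(12E)-heptadec-12-en-1-yl]cyclohex-2-ene-1,4,5-triol | CCCC/C=C/CCCCCCCCCCC[C@]1(O)C=C[C@@H](O)[C@H](O)C1 | target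

In the list, "[ring]" stands for the (1R,4R,5R)-1,4,5-tris(tert-butyldimethylsilyloxy)cyclohex-2-en-1-yl group.

**Totals**
The route has 19 steps in total. The longest linear sequence is 15 steps (8 to 27, steps 5–19). The chain arm (steps 1–4) joins at step 13.

**Three steps most likely to fail**

Step 7 (selenolate displacement at C3). The β-oxygen on C4 slows SN2, and E2 may compete. The fallback sets out from 9 and comes back at 13, so it bypasses steps 6–8 and needs no substitution at C3. Compound 9 is treated with NaH, CS2 and then MeI in THF at 0 °C, which gives the C3 O-alkyl S-methyl xanthate F1. This is heated in o-dichlorobenzene at 180 °C (Chugaev syn-elimination). The axial C3–O has only one cis hydrogen next to it, the equatorial C2–H, because the C4–H is trans-diaxial. The thermal cis-elimination can therefore give only the C2=C3 alkene 13.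

Step 13 (lithium aldol on a hindered α-silyloxy aldehyde). The risks are retro-aldol and migration of the C1 silyl group onto the new C1' lithium alkoxide. The fallback sets out from 7 and comes back at 19. Ketone 7 is converted with LiN(iPr)2 and Me3SiCl in THF at −78 °C into the kinetic trimethylsilyl enol ether F2. This is added to aldehyde 17 with BF3·OEt2 in CH2Cl2 at −78 °C (Mukaiyama aldol addition). No free alkoxide is formed, and aqueous work-up gives 19.

Step 18 (hydride displacement). The risks are E2 to chain alkenes and attack of the C1 silyloxy oxygen on C3' to close a tetrahydrofuran. The fallback sets out from 24 and comes back at 26. Alcohol 24 is heated with 1,1'-thiocarbonyldiimidazole and DMAP in toluene at 80 °C, which gives the O-alkyl imidazole-1-carbothioate F3. This is reduced with Bu3SnH and AIBN in benzene at 80 °C in the presence of 15 mol % PhSeSePh (Barton–McCombie deoxygenation). The PhSeH formed in situ transfers hydrogen to the C3' radical about a thousand times faster than the stannane does. That outruns the 5-exo closure onto the ring alkene.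

**Further compounds**
F1 | step 7 | C3 O-(methylsulfanylthiocarbonyl) derivative (S-methyl xanthate) of 9 | COC(=O)[C@]1(O)C[C@@H](OC(=S)SC)[C@H]2O[C@](C)(OC)[C@@](C)(OC)O[C@@H]2C1
F2 | step 13 | (11E)-2-(trimethylsilyloxy)hexadeca-1,11-diene | CCCC/C=C/CCCCCCCCC(=C)O[Si](C)(C)C
F3 | step 18 | C3' O-(imidazol-1-ylthiocarbonyl) derivative of 24 | CCCC/C=C/CCCCCCCCC(OC(=S)n2ccnc2)CC[C@]1(O[Si](C)(C)C(C)(C)C)C=C[C@@H](O[Si](C)(C)C(C)(C)C)[C@H](O[Si](C)(C)C(C)(C)C)C1
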